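# Proposed synthesis of (5E)-4-bromo-3-[(1R)-1-hydroxybutyl]-5-(iodomethylidene)furan-2(5H)-one (12)

## Analysis of the target

The target 12 is a fully substituted furan-2(5H)-one ring (O1, C2(=O), C3=C4, C5) that carries bromine on C4, an exocyclic C5=C6 double bond with iodine on C6, and a 1-hydroxybutyl chain (C1′–C4′) on C3. It has one stereocentre, C1′, which is R, and one stereogenic double bond, C5=C6, which is E: the iodine lies anti to the ring oxygen O1 and syn to the C4–Br bond, the more crowded and presumably less stable geometry. The two stereo-elements are three atoms apart and do not control each other, so each must be set by its own reagent-controlled event. C4 is a vinylogous acyl bromide and C6 the end of a 1,6-acceptor, so bases and nucleophiles displace halide by addition–elimination; the C6–I bond is light-sensitive and iodine atoms or iodide can equilibrate C5=C6 toward Z; the allylic C1′ carbinol can ionise or eliminate under strong acid. Two sub-structures are read as retrons: the array C1′(OH)–C3(=C4–Br)–C2(=O)–O1 is the β-bromo Morita–Baylis–Hillman adduct of an aldehyde and an alkynoate, and the unit O1–C5(=C6H–I), with O1 and I trans, is the anti adduct of an acyl oxygen and an iodonium ion across a terminal C5≡C6 alkyne. The difficulty is that every ring carbon is functionalised, three contiguous sp2 carbons (C4, C5, C6) bear three different heteroatoms, and both the kinetic E geometry and the carbinol must be installed on a skeleton that allows almost no later correction. The move chosen is a three-component, catalyst-controlled bromo-aldol union that builds the C3–C1′ bond, a C4–Br bond and the stereocentre at once from achiral one- to four-carbon pieces.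

## Retrosynthetic reasoning

**12 ⇒ 10 (cut O1–C5 and C6–I).** The E geometry cannot be reached by equilibration, but it is exactly what anti addition across a terminal alkyne gives. The forward reaction is a 5-exo-dig iodocyclisation in which the ester carbonyl oxygen of 10 attacks C5 anti to an electrophilic iodine on C6. It is placed last so that the E-iodide never meets a base, a nucleophile or a metal catalyst. It requires the ester and the alkyne of 10 to be cis across C3=C4.

**10 ⇒ 9 ⇒ 7 + 8 (cut C4–C5).** The tetrasubstituted C3=C4 alkene of 10 is traced to the 1,1-dibromoalkene 7, in which C4 carries two bromine atoms and therefore has no geometry. The forward reaction is a mono-Sonogashira coupling with alkyne 8 at the C4–Br bond cis to the ester, followed by removal of both silyl groups of 9 in one operation. This turns a geometry problem into a site-selection problem between a flat ester and a branched silyloxyalkyl group.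

**7 ⇒ 6 ⇒ 2 + 3 (cut C3–C1′ and one C4–Br; the key disconnection).** C1′ is the only stereocentre and sits on the α-carbon of a β-bromo-enoate, so the C3–C1′ bond is cut in the Morita–Baylis–Hillman sense. In the forward direction a bromide source adds to C4 of ynoate 2, and the resulting allenolate attacks aldehyde 3 on a chiral Lewis acid. Choosing the 3-bromoalkynoate 2 as acceptor is deliberate. If C4 already carried the C5≡C6 alkyne, the aldehyde would have to pass either bromine or the alkynyl group, two groups of similar size, and the C3=C4 geometry would be uncertain. With 2 both groups on C4 are bromine and the question does not arise. The precursor side is three achiral, trivial components.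

**2 ⇒ 1 (cut C4–Br).** Silver-catalysed bromination of the terminal alkyne 1.

## Alternatives that were turned down

**Alternative 1:** the textbook route for this family. Disconnection: C1′–O last, and before it C6–I, C4–Br and O1–C5 on a 4-oxopentanoic acid chain. Forward: 2-butyl-4-oxopentanoic acid A1 is brominated and cyclodehydrated in strong acid to 4-bromo-3-butyl-5-methylidenefuran-2(5H)-one A2. Iodination and dehydroiodination give 4-bromo-3-butyl-5-(iodomethylidene)furan-2(5H)-one A3, and radical bromination at C1′ with hydrolysis gives the carbinol. Turned down because: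
- the C6 geometry arises by elimination under thermodynamic control, which should favour Z (iodine next to O1, away from bromine);
- C1′ is functionalised through a radical, so the carbinol is racemic and the C6–I bond is at risk;
- the hot acid step tolerates no oxygen function on the chain.

Neither selectivity problem is solved, at a comparable step count.

**Alternative 2:** disconnection of O1–C5 and C4–Br in one step by bromolactonisation of a 2,3-allenoic acid. Forward: 2-[(1R)-1-hydroxybutyl]penta-2,3-dienoic acid A4 undergoes copper-mediated bromocyclisation to 4-bromo-3-[(1R)-1-hydroxybutyl]-5-methylfuran-2(5H)-one A5. The step is attractive: it makes the ring and the C4–Br bond with secure regiochemistry. It was turned down because C5 ends sp3 with H and CH3. Reaching C5=C6H–I then needs halogenation and elimination at C5 and again at C6. The C6 geometry would again be set by elimination rather than by addition, so Z is expected, and the sequence is longer than the whole route chosen.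

**Alternative 3:** disconnection of C3–C1′ last, on the intact halogenated ring. Forward: (5E)-4-bromo-5-(iodomethylidene)furan-2(5H)-one A6 is metalated at C3 and added to 3, or acylated to (5E)-4-bromo-3-butanoyl-5-(iodomethylidene)furan-2(5H)-one A7, which is reduced enantioselectively. Turned down because:
- A6 needs the same iodocyclisation, so nothing is saved;
- the stereocentre would be made last on the most fragile compound;
- a metalating base can exchange the C6–I bond or add at C4;
- the direct aldol is racemic;
- A7 is a doubly activated acceptor in which hydride should add in the conjugate sense and expel bromide.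

Key step: step 2

## Remarks before the steps

- Target numbering (O1, C2–C6, C1′–C4′) is used for all intermediates in the discussion; names follow normal nomenclature.
- Assumption: the (S)-configured oxazaborolidinium ion exposes the Si face of its boron-bound aldehyde, as in additions of silyl nucleophiles with this catalyst class. If the sense is the opposite, its antipode is used.

## Route

Step 1
Reactants: 1 methyl prop-2-ynoate
Product: 2 methyl 3-bromoprop-2-ynoate
Conditions: N-bromosuccinimide (1.1 equiv), AgNO3 (10 mol %), acetone, rt
Reagents that add atoms: N-bromosuccinimide, O=C1CCC(=O)N1Br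
Why: Silver-catalysed electrophilic bromination of a terminal alkyne: the silver acetylide is brominated at carbon, the ester is untouched, and 2 is a known, distillable (lachrymatory) liquid.

Step 2
Reactants: 2 methyl 3-bromoprop-2-ynoate; 3 butanal
Product: 6 methyl 3,3-dibromo-2-[(1R)-1-hydroxybutyl]prop-2-enoate, via silyl allenolate 4 (not isolated), via trimethylsilyl ether 5 (not isolated)
Conditions: bromotrimethylsilane (1.5 equiv), (S)-1-(2-methylphenyl)-3,3-diphenyltetrahydro-1H,3H-pyrrolo[1,2-c][1,3,2]oxazaborole activated with HN(SO2CF3)2 (20 mol %), CH2Cl2, −78 °C; then 1 M HCl, THF, 0 °C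
Reagents that add atoms: bromotrimethylsilane, C[Si](C)(C)Br
Why: Proposed new method: bromide from bromotrimethylsilane adds in conjugate fashion to C4 of the Lewis-acid-activated ynoate 2 and silylation of the allenolate gives the 4,4-dibromoallenyl silyl ketene acetal 4, whose C3 then attacks butanal held on the chiral oxazaborolidinium ion in a Mukaiyama-type aldol step; silyl transfer to the aldolate gives 5 and frees the catalyst, and acidic work-up gives 6. The closest known reaction type is the Lewis-acid-mediated halo-aldol (β-halo Morita–Baylis–Hillman) three-component coupling of propiolates, silyl or metal halides and aldehydes, including its oxazaborolidinium-catalysed enantioselective form with iodotrimethylsilane; new here are a 3-bromoalkynoate as acceptor and bromide as the halide. No ring is closed. The single stereocentre C1′ is set by the catalyst: the aldehyde binds to boron with its formyl C–H held by the ring oxygen, one aryl group shields the Re face, and C3 of 4 attacks the Si face, which gives the (R)-carbinol. The step needs attack through C3 only, 1,2-addition to the aldehyde and enantioface selectivity, but no alkene geometry, because C4 of 4 carries two identical bromine atoms and either approach of the aldehyde past C4 gives the same tetrasubstituted alkene. The bromine already on C4 makes that carbon more electrophilic than in a simple propiolate, which should offset the lower nucleophilicity of bromide compared with iodide.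

Step 3
Reactants: 6 methyl 3,3-dibromo-2-[(1R)-1-hydroxybutyl]prop-2-enoate
Product: 7 methyl 3,3-dibromo-2-[(1R)-1-{[tert-butyl(dimethyl)silyl]oxy}butyl]prop-2-enoate
Conditions: tert-butyldimethylsilyl triflate (1.3 equiv), 2,6-lutidine (2 equiv), CH2Cl2, −78 to 0 °C
Reagents that add atoms: tert-butyldimethylsilyl triflate, CC(C)(C)[Si](C)(C)OS(=O)(=O)C(F)(F)F
Why: Standard silylation of a hindered secondary alcohol with a silyl triflate and a non-nucleophilic base; the bulky, non-coordinating silyl ether is wanted for the site selection in step 4, and C1′ is not touched.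

Step 4
Reactants: 7 methyl 3,3-dibromo-2-[(1R)-1-{[tert-butyl(dimethyl)silyl]oxy}butyl]prop-2-enoate; 8 ethynyltrimethylsilane
Product: 9 methyl (2E)-3-bromo-2-[(1R)-1-{[tert-butyl(dimethyl)silyl]oxy}butyl]-5-(trimethylsilyl)pent-2-en-4-ynoate
Conditions: 8 (1.05 equiv), PdCl2(PPh3)2 (5 mol %), CuI (10 mol %), Et3N (3 equiv), THF, 0 °C to rt
Reagents that add atoms: none
Why: Sonogashira coupling in its known form as site-selective mono-alkynylation of a 1,1-dibromoalkene: zerovalent palladium should insert into the C4–Br bond cis to the ester, which is the less shielded one (a twisted, flat ester against a branched silyloxybutyl group) and the one where the ester carbonyl can guide the metal. One equivalent of 8 and the greater hindrance of the remaining bromine should stop the reaction at 9, in which ester and alkyne are cis (E by the sequence rule, because bromine outranks the alkynyl carbon).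

Step 5
Reactants: 9 methyl (2E)-3-bromo-2-[(1R)-1-{[tert-butyl(dimethyl)silyl]oxy}butyl]-5-(trimethylsilyl)pent-2-en-4-ynoate
Product: 10 methyl (2E)-3-bromo-2-[(1R)-1-hydroxybutyl]pent-2-en-4-ynoate
Conditions: tetrabutylammonium fluoride (3 equiv), AcOH (3 equiv), THF, 0 °C to rt
Reagents that add atoms: none
Why: Fluoride cleaves the C(sp)–Si and O–Si bonds in one operation, and acetic acid buffers the medium so that no alkoxide adds to C4; the freed hydroxyl is trans to the alkyne across C3=C4 and cannot cyclise onto it.

Step 6
Reactants: 10 methyl (2E)-3-bromo-2-[(1R)-1-hydroxybutyl]pent-2-en-4-ynoate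
Product: 12 (5E)-4-bromo-3-[(1R)-1-hydroxybutyl]-5-(iodomethylidene)furan-2(5H)-one, via methoxyfuranium iodide 11 (not isolated)
Conditions: I2 (3 equiv), MeCN, 0 °C to rt, in the dark
Reagents that add atoms: iodine, II
Why: Electrophilic 5-exo-dig iodocyclisation of a cis-enynoate ester: iodine activates the terminal alkyne with the positive charge developing on the internal carbon C5, the ester carbonyl oxygen attacks C5 anti to iodine to give the methoxyfuranium ion 11, and iodide removes the methyl group. Anti addition places iodine trans to O1, which is the required E geometry; darkness, a short reaction time and a thiosulfate quench should keep the kinetic isomer from equilibrating.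

## Compound list

1 | methyl prop-2-ynoate | C#CC(=O)OC | starting material
2 | methyl 3-bromoprop-2-ynoate | BrC#CC(=O)OC | intermediate
3 | butanal | CCCC=O | starting material
4 | [(3,3-dibromo-1-methoxypropa-1,2-dien-1-yl)oxy]trimethylsilane | COC(O[Si](C)(C)C)=C=C(Br)Br | intermediate
5 | methyl 3,3-dibromo-2-[(1R)-1-(trimethylsilyloxy)butyl]prop-2-enoate | CCC[C@@H](O[Si](C)(C)C)C(C(=O)OC)=C(Br)Br | intermediate
6 | methyl 3,3-dibromo-2-[(1R)-1-hydroxybutyl]prop-2-enoate | CCC[C@@H](O)C(C(=O)OC)=C(Br)Br | intermediate
7 | methyl 3,3-dibromo-2-[(1R)-1-{[tert-butyl(dimethyl)silyl]oxy}butyl]prop-2-enoate | CCC[C@@H](O[Si](C)(C)C(C)(C)C)C(C(=O)OC)=C(Br)Br | intermediate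
8 | ethynyltrimethylsilane | C#C[Si](C)(C)C | starting material
9 | methyl (2E)-3-bromo-2-[(1R)-1-{[tert-butyl(dimethyl)silyl]oxy}butyl]-5-(trimethylsilyl)pent-2-en-4-ynoate | CCC[C@@H](O[Si](C)(C)C(C)(C)C)/C(C(=O)OC)=C(\Br)C#C[Si](C)(C)C | intermediate
10 | methyl (2E)-3-bromo-2-[(1R)-1-hydroxybutyl]pent-2-en-4-ynoate | CCC[C@@H](O)/C(C(=O)OC)=C(\Br)C#C | intermediate
11 | (5E)-4-bromo-3-[(1R)-1-hydroxybutyl]-5-(iodomethylidene)-2-methoxy-5H-furan-1-ium iodide | CCC[C@@H](O)C1=C(Br)/C(=C\I)[O+]=C1OC.[I-] | intermediate
12 | (5E)-4-bromo-3-[(1R)-1-hydroxybutyl]-5-(iodomethylidene)furan-2(5H)-one | CCC[C@@H](O)C1=C(Br)/C(=C\I)OC1=O | target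

## Step count and risk

Total: 6 steps. Longest linear sequence: 6 steps (1 → 2 → 6 → 7 → 9 → 10 → 12).

**Step 2 (key step, labelled as a proposed new method).** What may go wrong:
- conjugate addition of bromide to 2 may be slow or reversible, so that catalyst turnover is poor;
- an uncatalysed background aldol may erode the enantioface selectivity;
- facial discrimination may be weak for an unbranched aldehyde.

The fallback uses known chemistry, sets out from 3 and returns at 7. Butanal is coupled with 1,1,1,3,3,3-hexafluoropropan-2-yl acrylate under β-isocupreidine (C19H22N2O2) catalysis in DMF at −55 °C. This is a known enantioselective Morita–Baylis–Hillman reaction and should give 1,1,1,3,3,3-hexafluoropropan-2-yl (3R)-3-hydroxy-2-methylidenehexanoate F1. Methanolysis (MeOH, catalytic NaOMe, 0 °C) should give methyl (3R)-3-hydroxy-2-methylidenehexanoate F2. Silylation (tert-butyldimethylsilyl triflate, 2,6-lutidine) should give methyl (3R)-3-{[tert-butyl(dimethyl)silyl]oxy}-2-methylidenehexanoate F3. Ozonolysis (O3, CH2Cl2, −78 °C; then Me2S) should give the α-keto ester methyl (3R)-3-{[tert-butyl(dimethyl)silyl]oxy}-2-oxohexanoate F4. Ramirez dibromo-olefination (CBr4, PPh3, CH2Cl2, 0 °C) should then give 7. This costs three more steps but still delivers the symmetric CBr2 terminus.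

**Step 4.** What may go wrong: poor discrimination between the two diastereotopic C4–Br bonds in the oxidative addition, and a second coupling at the remaining bromine. The fallback sets out from 7 and returns at 9, and replaces catalyst-controlled site selection by chelation-controlled metalation. Bromine–magnesium exchange with iPrMgCl·LiCl in THF at −78 °C, directed by the ester carbonyl, should give the carbenoid methyl (2E)-3-bromo-3-(chloromagnesio)-2-[(1R)-1-{[tert-butyl(dimethyl)silyl]oxy}butyl]prop-2-enoate F5. Trapping with I2 should give, with retention, methyl (2Z)-3-bromo-3-iodo-2-[(1R)-1-{[tert-butyl(dimethyl)silyl]oxy}butyl]prop-2-enoate F6. Sonogashira coupling with 8 (PdCl2(PPh3)2, CuI, Et3N, 0 °C) then takes place at the C–I bond, whichever position it occupies, and gives 9.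

**Step 6.** What may go wrong:
- competing 6-endo closure to a pyranone;
- rotation about C5–C6 in the cationic intermediate before the methyl group is lost;
- iodine-atom or iodide-mediated equilibration of C5=C6 toward Z;
- simple addition of iodine across the alkyne.

The fallback sets out from 10 and returns at 12, and uses a carboxylate instead of an ester as the nucleophile, so that no cationic intermediate is formed. Mild hydrolysis (Me3SnOH, 1,2-dichloroethane, 70 °C; dilute HCl work-up) should give (2E)-3-bromo-2-[(1R)-1-hydroxybutyl]pent-2-en-4-ynoic acid F7. Classical iodolactonisation (I2, NaHCO3, MeCN, 0 °C, dark) should give 12.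

**Step 5.** What may go wrong: loss of bromide by addition–elimination at C4 if the fluoride medium becomes basic, and slow cleavage of the hindered silyl ether. The fallback sets out from 7 and returns at 12. It avoids both the carbon-bound silyl group and fluoride at the ester stage. Negishi coupling of 7 with ethynylzinc bromide (from ethynylmagnesium bromide and ZnBr2; Pd(PPh3)4, THF, 0 °C to rt) should give methyl (2E)-3-bromo-2-[(1R)-1-{[tert-butyl(dimethyl)silyl]oxy}butyl]pent-2-en-4-ynoate F8. Iodocyclisation (I2, MeCN, dark) should give (5E)-4-bromo-3-[(1R)-1-{[tert-butyl(dimethyl)silyl]oxy}butyl]-5-(iodomethylidene)furan-2(5H)-one F9, and HF·pyridine in THF should give 12.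

## Further compounds

F1 | step 2 | 1,1,1,3,3,3-hexafluoropropan-2-yl (3R)-3-hydroxy-2-methylidenehexanoate | CCC[C@@H](O)C(=C)C(=O)OC(C(F)(F)F)C(F)(F)F
F2 | step 2 | methyl (3R)-3-hydroxy-2-methylidenehexanoate | CCC[C@@H](O)C(=C)C(=O)OC
F3 | step 2 | methyl (3R)-3-{[tert-butyl(dimethyl)silyl]oxy}-2-methylidenehexanoate | CCC[C@@H](O[Si](C)(C)C(C)(C)C)C(=C)C(=O)OC
F4 | step 2 | methyl (3R)-3-{[tert-butyl(dimethyl)silyl]oxy}-2-oxohexanoate | CCC[C@@H](O[Si](C)(C)C(C)(C)C)C(=O)C(=O)OC
F5 | step 4 | methyl (2E)-3-bromo-3-(chloromagnesio)-2-[(1R)-1-{[tert-butyl(dimethyl)silyl]oxy}butyl]prop-2-enoate | CCC[C@@H](O[Si](C)(C)C(C)(C)C)/C(C(=O)OC)=C(\Br)[Mg]Cl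
F6 | step 4 | methyl (2Z)-3-bromo-3-iodo-2-[(1R)-1-{[tert-butyl(dimethyl)silyl]oxy}butyl]prop-2-enoate | CCC[C@@H](O[Si](C)(C)C(C)(C)C)/C(C(=O)OC)=C(\Br)I
F7 | step 6 | (2E)-3-bromo-2-[(1R)-1-hydroxybutyl]pent-2-en-4-ynoic acid | CCC[C@@H](O)/C(C(=O)O)=C(\Br)C#C
F8 | step 5 | methyl (2E)-3-bromo-2-[(1R)-1-{[tert-butyl(dimethyl)silyl]oxy}butyl]pent-2-en-4-ynoate | CCC[C@@H](O[Si](C)(C)C(C)(C)C)/C(C(=O)OC)=C(\Br)C#C
F9 | step 5 | (5E)-4-bromo-3-[(1R)-1-{[tert-butyl(dimethyl)silyl]oxy}butyl]-5-(iodomethylidene)furan-2(5H)-one | CCC[C@@H](O[Si](C)(C)C(C)(C)C)C1=C(Br)/C(=C\I)OC1=O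
A1 | alternative 1 | 2-butyl-4-oxopentanoic acid | CCCCC(CC(C)=O)C(=O)O
A2 | alternative 1 | 4-bromo-3-butyl-5-methylidenefuran-2(5H)-one | CCCCC1=C(Br)C(=C)OC1=O
A3 | alternative 1 | (5Z)-4-bromo-3-butyl-5-(iodomethylidene)furan-2(5H)-one | CCCCC1=C(Br)/C(=C/I)OC1=O
A4 | alternative 2 | 2-[(1R)-1-hydroxybutyl]penta-2,3-dienoic acid | CCC[C@@H](O)C(C(=O)O)=C=CC
A5 | alternative 2 | 4-bromo-3-[(1R)-1-hydroxybutyl]-5-methylfuran-2(5H)-one | CCC[C@@H](O)C1=C(Br)C(C)OC1=O
A6 | alternative 3 | (5E)-4-bromo-5-(iodomethylidene)furan-2(5H)-one | O=C1C=C(Br)/C(=C\I)O1
A7 | alternative 3 | (5E)-4-bromo-3-butanoyl-5-(iodomethylidene)furan-2(5H)-one | CCCC(=O)C1=C(Br)/C(=C\I)OC1=O
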